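This flask cannot hold more target than the free base charged to it can pay for.

| setting | Thursday's | Tuesday's | flask |
|---|---|---|---|
| acidic substrate | 0.10 M | 0.10 M | 0.10 M |
| free base | 0.90 equiv | 0.90 equiv | 0.900 equiv |
| electrophile | 0.75 equiv | 3 equiv | 1.50 equiv |
| remark | run made earlier | run made earlier |  |
| time |  |  | 20 min |

| run | time / min | target / % |
|---|---|---|
| Thursday's | 0.500 | 33 |
| Thursday's | 1.33 | 54 |
| Thursday's | 2.50 | 58 |
| Thursday's | 5.00 | 57 |
| Thursday's | 10.0 | 55 |
| Thursday's | 20.0 | 48 |
| Tuesday's | 0.500 | 82 |
| Tuesday's | 1.33 | 85 |
| Tuesday's | 2.50 | 82 |
| Tuesday's | 5.00 | 75 |
| Tuesday's | 10.0 | 65 |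
| Tuesday's | 20.0 | 56 |

(each reading ± 1.5 percentage points)

- the best time, 20 min at the latest, for target
- the amount of target, in percent of the acidic substrate charged, at that time
- earliest time at which at least nineteen twentieths of that best amount are there, in min
- latest time at which they still are, in min

1. I take each target to cost one free base and one electrophile, so I write the balance of the reagent charged in the smaller amount, the limiting reagent. In this flask that is free base, at 0.900 equiv against 1.50 equiv of electrophile. I therefore call 90.0% its ceiling, the smaller of the two charges as a percentage of the acidic substrate charged.

2. My first way to the best amount uses the fact that the flask's electrophile charge is the geometric mean of the two earlier charges. Averaging the highest readings, 58% on Thursday and 85% on Tuesday, gives 71.5%.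

3. My second way starts from the ceiling. Tuesday's run has the ceiling 90.0% and reads highest at 1.33 min. The flask has half of Tuesday's electrophile, so I expect it to take twice as long, which puts its peak near 2.66 min. At 2.50 min, the nearest reading to that time, Tuesday's run stands 8 percentage points under its ceiling, and taking the same shortfall for this flask gives 82.0%.

4. The two ways part by 11 points. Thursday's ceiling is 75.0%, set by electrophile rather than free base and lower than this flask's. The average therefore mixes highest readings from under two different ceilings, so the first way cheats, and I commit to 82.0%.

5. The forecast puts the best at 2.3 min with 80%, held from 1.2 min to 5 min, and says of the loss: “It is only weakly dependent on electrophile.”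

6. The flask gives 78.4% at 2.31 min, 3.6 points under my reckoning, and the span asked for runs from 1.16 min to 4.82 min.

    acidic substrate + free base ⇌ protonated base + anion, settled at all times (K = 9.60)
    electrophile + anion → target (k = 28.0 M⁻¹ min⁻¹)
    anion → decomposed reagent (k = 0.120 min⁻¹)
    target ⇌ isomer of the product (K = 0.850, k = 0.0370 min⁻¹)

At 20.0 min the flask holds 54.9% target, 31.4% isomer of the product and 3.67% decomposed reagent, together 90.0% against the ceiling of 90.0%, with free base at 0%. The neighbour charged with 0.230 equiv of free base has a ceiling of 23.0%, and its best is 21.3%. At 20.0 min its target, isomer of the product and decomposed reagent sum to 23.0%, with 77.0% of the acidic substrate left.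

The readings were computed from invented constants.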